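Find how much product this flask holds at 20 h and which remedy adds most. On the suspect list, free catalyst opens the substrate to the open intermediate and binds that as catalyst intermediate, reagent then releases product and free catalyst, and free catalyst may pass into spent catalyst.

| flask | substrate | reagent | free catalyst | temperature | remark | time |
|---|---|---|---|---|---|---|
| theta | 0.10 M | 0.18 M | 0.10 mM | 35 °C | the very flask that is asked about, followed so far |  |
| gamma | 0.10 M | 0.18 M | 0.10 mM | 30 °C | run made earlier |  |
| flask | 0.10 M | 0.180 M | 0.10 mM | 35 °C |  | 20 h |

- theta (time / h: product / %): 2.00: 4.3; 4.00: 8.7; 6.00: 13.0; 8.00: 14.8; 10.0: 15.3; 12.0: 17.0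
- gamma (time / h: product / %): 2.00: 4.0; 4.00: 9.4; 6.00: 14.1; 8.00: 16.4; 10.0: 21.2; 12.0: 23.5

(scatter of a reading: 0.5 percentage points)

- north: at 20 h take out 90% of the product then present, then wait 6.0 h
- south: change nothing and wait 6.0 h more
- east: at 20 h raise the temperature by 15 K, then wait 6.0 h
- south-east: at 20 h add free catalyst, 50.0% of the amount charged, then wait 6.0 h
- south-west: at 20 h add reagent, 50.0% of the amount charged, then wait 6.0 h

- what is taken out of product is counted as made
- on the list of suspects stand: substrate + free catalyst <-> free catalyst + open intermediate; free catalyst + open intermediate <-> catalyst intermediate; reagent + catalyst intermediate <-> free catalyst + product; free catalyst -> spent catalyst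
- additions bring no volume worth counting

* product, in percent of the substrate first charged, at 20 h
* the remedy with the largest gain of product, or "none" below 2 percentage points (north / south / east / south-east / south-west / none)
* product present, with what was taken out counted in, in percent of the substrate first charged, after south-east
* product present, with what was taken out counted in, in percent of the substrate first charged, after south-west

One thing jars: the theta flask at 35 °C reads 17.0% at 12.0 h, while the colder gamma run reads 23.5%, so the warmer flask holds less.

Clear this with slopes, in fractions of the charged substrate per hour. Take a steady catalyst as the zero of the scale: early slope a equals late slope b, and their ratio is one. For theta: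

a = 13.0% / 6.00 h = 0.0217 h⁻¹, centred at 3.00 h

b = (17.0% − 14.8%) / (12.0 h − 8.00 h) = 0.00550 h⁻¹, centred at 10.0 h

The ratio a/b reads 3.95 in theta and 1.32 in gamma, so read a catalyst that fades faster when warmer. Read its time constant in theta as:

τ = (centre of b − centre of a) / ln(a/b) = 5.11 h

Now define W, the capacity of one catalyst charge: the product it makes in theta before it fades out, which is the turnover number in percent of the substrate. Add the tail to the last reading:

W = 17.0% + bτ·exp(−(12.0 h − 10.0 h)/τ) = 18.9%

Slope b rests on readings of scatter 0.5 percentage points, so W is a reading too. My reckoning gives 18.5% at 20 h. If a fresh charge fades with the same τ, it adds 6.5 points over 6.0 h, which makes 25.0%.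

The forecast says 18.5%, south-east, 24.5% after south-east, which is lower than my figure, and 19.8% after south-west. It names “thermally faster catalyst death” as the likely cause.

The flask gives 18.2%, and south-east wins with a gain of 6.8 points, reaching 24.9%; south-west reaches 18.6%.

    substrate + free catalyst ⇌ free catalyst + open intermediate (K = 0.320, k = 2010 M⁻¹ h⁻¹, Ea = 56.0 kJ mol⁻¹, ΔH = −24.0 kJ mol⁻¹)
    free catalyst + open intermediate ⇌ catalyst intermediate (K = 12.0 M⁻¹, k = 3.80 × 10⁵ M⁻¹ h⁻¹, Ea = 51.0 kJ mol⁻¹, ΔH = −78.0 kJ mol⁻¹)
    reagent + catalyst intermediate ⇌ free catalyst + product (K = 19.0, k = 1650 M⁻¹ h⁻¹, Ea = 64.0 kJ mol⁻¹, ΔH = −11.0 kJ mol⁻¹)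
    free catalyst → spent catalyst (k = 0.230 h⁻¹, Ea = 96.0 kJ mol⁻¹)
    (constants at 35 °C)

At 20.0 h this flask holds 98.0% of its catalyst as spent catalyst, with 67% of its substrate left. Its 18.2% plus the 6.5 points reckoned for the fresh charge gives 24.7%, beside the 24.9% it reaches after south-east. Carry W to the neighbour charged with 1.7 × 10⁻⁴ M of free catalyst, scaling the reckoned value by charge: 18.5% × 1.70 = 31.5%. That neighbour stands at 30.4% at 20.0 h, with 56% of its substrate left.

(The data stem from a simulated flask on assumed constants, noise included.)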